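## Retrosynthetic overview

1. The last bond made is the E-alkene between quaternary C6 of the cyclohexene and C8 of coumarin B, by Horner–Wadsworth–Emmons coupling of aldehyde 26 with phosphonate 31. The pyranone ring of coumarin B comes from 2-methylresorcinol by Pechmann condensation.
2. The pyranone ring of coumarin A is annulated late onto a 2,4-dimethoxyphenyl placeholder (formylation, ortho-demethylation, Wittig lactonisation), because a coumarin would not survive the amide base of the key step.
3. Feature: in the cyclohexene (C1 = CH carrying coumarin A, C2=C3(CH3), C4, C5, quaternary C6) the C1–C6 bond joins allylic C1 to C6, whose exocyclic styryl carbon can be a carboxyl carbon. O=C–C6–C1–C2=C3 is then a γ,δ-unsaturated acid, the retron of an ester-enolate Claisen shift, so the carbocycle is made from δ-lactone 12 through its silyl ketene acetal.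
4. Lactone 12 comes from (R)-linalool by ozonolysis, one-carbon homologation to the δ-lactone, α-methylation and Heck arylation of the vinyl group. Its carbinol carbon is the only source of chirality.
5. Ring order: δ-lactone (template) → cyclohexene (step 7) → pyranone of coumarin A (step 12); pyranone of coumarin B in a separate branch (step 15).

Key step: step 7

Assumption: (R)-(−)-linalool of high enantiomeric purity is the source of chirality; the optical purity of every later compound is limited by it.

## Route

Step 1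
Reactants: 1 (R)-linalool
Product: 4 (5R)-5-ethenyl-5-methyloxolan-2-ol (anomer mixture), via secondary ozonide 2 (not isolated), via open hydroxy aldehyde 3 (not isolated)
Conditions: O3 (1.0 equiv, metered), CH2Cl2, −78 °C; then Me2S, −78 °C → rt
Reagents that add atoms: ozone, [O-][O+]=O
Why: Ozone adds much faster to the electron-rich trisubstituted alkene than to the vinyl group, so a metered single equivalent cleaves only the isopropylidene end (chemoselective ozonolysis with reductive work-up), and the liberated γ-hydroxy aldehyde closes to the five-membered lactol without touching the carbinol stereocentre.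

Step 2
Reactants: 4 (5R)-5-ethenyl-5-methyloxolan-2-ol
Product: 5 (3R)-7-methoxy-3-methylhepta-1,6-dien-3-ol (E/Z mixture)
Conditions: [Ph3PCH2OMe]Cl (2.5 equiv), KOtBu (2.5 equiv), THF, 0 °C; then 4, 0 °C → rt
Reagents that add atoms: (methoxymethyl)triphenylphosphonium chloride, COC[P+](c1ccccc1)(c1ccccc1)c1ccccc1.[Cl-]
Why: Wittig olefination of the lactol through its open hydroxy-aldehyde form with the methoxymethylene ylide (an excess covers the free hydroxyl) adds the one carbon that will become the lactone carbonyl.

Step 3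
Reactants: 5 (3R)-7-methoxy-3-methylhepta-1,6-dien-3-ol
Product: 7 (6R)-6-ethenyl-6-methyloxan-2-ol (anomer mixture), via open hydroxy aldehyde 6 (not isolated)
Conditions: 0.5 M HCl (cat.), THF–H2O, 0 °C → rt
Reagents that add atoms: water, O
Why: Acid-catalysed enol ether hydrolysis is far faster than ionisation of the tertiary allylic alcohol under these dilute, cold conditions, and the δ-hydroxy aldehyde that results closes to the six-membered lactol.

Step 4
Reactants: 7 (6R)-6-ethenyl-6-methyloxan-2-ol
Product: 8 (6R)-6-ethenyl-6-methyloxan-2-one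
Conditions: TEMPO (10 mol %), PhI(OAc)2 (1.3 equiv), CH2Cl2, rt
Reagents that add atoms: none
Why: The oxoammonium salt formed from TEMPO and PhI(OAc)2 oxidises the hemiacetal C–H of the lactol to the lactone and leaves the vinyl group alone (TEMPO-mediated lactol oxidation).

Step 5
Reactants: 8 (6R)-6-ethenyl-6-methyloxan-2-one
Product: 10 (6R)-6-ethenyl-3,6-dimethyloxan-2-one (both C3 epimers), via lithium enolate 9 (not isolated)
Conditions: LiN(iPr)2 (1.05 equiv), THF, −78 °C; MeI (3 equiv), −78 → −40 °C
Reagents that add atoms: iodomethane, CI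
Why: Kinetic deprotonation gives the lactone enolate, which is C-methylated by iodomethane at low temperature (enolate alkylation); the new α-stereocentre need not be controlled because it becomes trigonal in step 7.

Step 6
Reactants: 10 (6R)-6-ethenyl-3,6-dimethyloxan-2-one; 11 1-iodo-2,4-dimethoxybenzene
Product: 12 (6R)-6-[(E)-2-(2,4-dimethoxyphenyl)ethenyl]-3,6-dimethyloxan-2-one (both C3 epimers)
Conditions: Pd(OAc)2 (5 mol %), Ag2CO3 (0.6 equiv), toluene, 80 °C; chromatography on Et3N-deactivated silica
Reagents that add atoms: none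
Why: Mizoroki–Heck arylation: the arylpalladium species formed from 11 adds its aryl group to the terminal vinyl carbon and syn β-hydride elimination, possible only towards the benzylic CH2, gives the E-styrene, while phosphine-free Pd(OAc)2 with Ag2CO3 as iodide scavenger favours β-hydride over β-acyloxy elimination so that the allylic lactone C–O bond is kept.

Step 7
Reactants: 12 (6R)-6-[(E)-2-(2,4-dimethoxyphenyl)ethenyl]-3,6-dimethyloxan-2-one
Product: 16 (1S,2S)-2-(2,4-dimethoxyphenyl)-1,4-dimethylcyclohex-3-ene-1-carboxylic acid, via lithium enolate 13 (not isolated), via silyl ketene acetal 14 (not isolated), via silyl ester 15 (not isolated)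
Conditions: LiN(iPr)2 (1.2 equiv), THF, −78 °C; tBuMe2SiCl (1.3 equiv), DMPU, −78 °C → rt; solvent switch to toluene, 105 °C (base-washed glassware); then 1 M HCl (cat.), THF–H2O, rt
Reagents that add atoms: none
Why: Deprotonation at the lactone α-carbon C3 and O-silylation give the cyclic silyl ketene acetal 14, whose C3=C2(OSi)–O1–C6–CH=CHAr array undergoes a concerted suprafacial [3,3]-sigmatropic shift, an Ireland–Claisen rearrangement whose closest known type is the rearrangement of 6-alkenyl δ-lactone silyl ketene acetals to cyclohex-3-enecarboxylic acids. The carbocycle (lactone C3, C4, C5, C6 and the two styryl carbons) closes by bond formation between C3 and the aryl-bearing styryl carbon while the C6–O1 bond breaks, so the six-membered lactone is traded for a six-membered carbocycle and the carboxyl group becomes exocyclic. Because the C4–C5 chain ties C3 to C6, the six-atom array can only react through a boat inside a bicyclo[2.2.2]octane-like transition state, and the ring also fixes the ketene acetal geometry (C4 cis to O1). The quaternary centre (C1 of 16) is set by this enforced boat and the methine centre (C2 of 16) by delivery of C3 to the styryl face from which O1 departs, so both follow from the single (6R) carbinol centre, which is consumed, and the E geometry of the styrene places the aryl group cis to the carboxyl. The step needs O-silylation rather than C-silylation and a concerted shift rather than ionisation of the electron-rich tertiary allylic C–O bond, which the hard silyl chloride in DMPU, the non-polar solvent and the exclusion of acid until the shift is complete are meant to secure. Mild aqueous acid then hydrolyses silyl ester 15 to the acid.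

Step 8
Reactants: 16 (1S,2S)-2-(2,4-dimethoxyphenyl)-1,4-dimethylcyclohex-3-ene-1-carboxylic acid
Product: 17 [(1S,2R)-2-(2,4-dimethoxyphenyl)-1,4-dimethylcyclohex-3-en-1-yl]methanol
Conditions: LiAlH4, THF, 0 °C → reflux; aqueous work-up
Reagents that add atoms: none
Why: LiAlH4 reduces the hindered carboxylic acid to the neopentyl-type primary alcohol (hydride reduction), and neither stereocentre can epimerise because C1 is quaternary and C2 carries no acidifying group (the descriptor at C2 changes only through the priority rules).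

Step 9
Reactants: 17 [(1S,2R)-2-(2,4-dimethoxyphenyl)-1,4-dimethylcyclohex-3-en-1-yl]methanol
Product: 18 [(1S,2R)-2-(2,4-dimethoxyphenyl)-1,4-dimethylcyclohex-3-en-1-yl]methyl acetate
Conditions: Ac2O, pyridine, DMAP (cat.), CH2Cl2, rt
Reagents that add atoms: acetic anhydride, CC(=O)OC(C)=O
Why: DMAP-catalysed acetylation masks the alcohol as an ester that tolerates the Vilsmeier reagent, BCl3 and the hot Wittig step.

Step 10
Reactants: 18 [(1S,2R)-2-(2,4-dimethoxyphenyl)-1,4-dimethylcyclohex-3-en-1-yl]methyl acetate
Product: 20 [(1S,2R)-2-(5-formyl-2,4-dimethoxyphenyl)-1,4-dimethylcyclohex-3-en-1-yl]methyl acetate, via aryl iminium salt 19 (not isolated)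
Conditions: POCl3, DMF, 0 → 50 °C; then aq. NaOAc
Reagents that add atoms: N,N-dimethylformamide, CN(C)C=O; water, O
Why: Vilsmeier–Haack formylation: the chloroiminium electrophile attacks C5 of the aryl ring, the position para to the 2-methoxy and ortho to the 4-methoxy group (C3 between the two methoxy groups is blocked sterically), and the iminium salt 19 is hydrolysed on work-up.

Step 11
Reactants: 20 [(1S,2R)-2-(5-formyl-2,4-dimethoxyphenyl)-1,4-dimethylcyclohex-3-en-1-yl]methyl acetate
Product: 22 [(1S,2R)-2-(5-formyl-4-hydroxy-2-methoxyphenyl)-1,4-dimethylcyclohex-3-en-1-yl]methyl acetate, via aryloxydichloroborane 21 (not isolated)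
Conditions: BCl3 (1.5 equiv), CH2Cl2, −78 → −10 °C; then H2O
Reagents that add atoms: none
Why: BCl3 chelates between the formyl oxygen and the ortho methoxy oxygen and cleaves only that methyl ether (chelation-directed demethylation), the low temperature sparing the acetate, the para methoxy group and the ring alkene.

Step 12
Reactants: 22 [(1S,2R)-2-(5-formyl-4-hydroxy-2-methoxyphenyl)-1,4-dimethylcyclohex-3-en-1-yl]methyl acetate
Product: 24 [(1S,2R)-2-(7-methoxy-2-oxo-2H-chromen-6-yl)-1,4-dimethylcyclohex-3-en-1-yl]methyl acetate, via o-hydroxycinnamate ester 23 (not isolated)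
Conditions: Ph3P=CHCO2Et, N,N-diethylaniline, reflux
Reagents that add atoms: ethyl (triphenylphosphoranylidene)acetate, CCOC(=O)C=P(c1ccccc1)(c1ccccc1)c1ccccc1
Why: Wittig olefination of the salicylaldehyde gives the o-hydroxycinnamate 23, whose double bond equilibrates at the temperature of boiling N,N-diethylaniline so that the Z isomer lactonises with loss of ethanol to the coumarin (Wittig–lactonisation coumarin synthesis).

Step 13
Reactants: 24 [(1S,2R)-2-(7-methoxy-2-oxo-2H-chromen-6-yl)-1,4-dimethylcyclohex-3-en-1-yl]methyl acetate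
Product: 25 6-[(1R,6S)-6-(hydroxymethyl)-3,6-dimethylcyclohex-2-en-1-yl]-7-methoxy-2H-chromen-2-one
Conditions: K2CO3 (cat.), MeOH, rt; work-up at pH 3
Reagents that add atoms: none
Why: Base-catalysed transesterification with methanol removes the acetate, and any methoxide opening of the coumarin lactone is reversed on acidification because the Z-cinnamate recloses.

Step 14
Reactants: 25 6-[(1R,6S)-6-(hydroxymethyl)-3,6-dimethylcyclohex-2-en-1-yl]-7-methoxy-2H-chromen-2-one
Product: 26 (1S,2S)-2-(7-methoxy-2-oxo-2H-chromen-6-yl)-1,4-dimethylcyclohex-3-ene-1-carbaldehyde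
Conditions: Dess–Martin periodinane, CH2Cl2, rt
Reagents that add atoms: none
Why: Dess–Martin oxidation stops at the aldehyde under neutral conditions, and the aldehyde has no α-hydrogen, so the quaternary centre is safe.

Step 15
Reactants: 27 2-methylresorcinol
Product: 28 7-hydroxy-8-methyl-2H-chromen-2-one
Conditions: malic acid, conc. H2SO4, 100 °C
Reagents that add atoms: malic acid, OC(CC(=O)O)C(=O)O
Why: Pechmann condensation: malic acid loses CO and water in H2SO4 to give formylacetic acid, which alkylates C4 of 2-methylresorcinol (ortho to one hydroxyl, para to the other) and lactonises, leaving the methyl group at C8 of the coumarin.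

Step 16
Reactants: 28 7-hydroxy-8-methyl-2H-chromen-2-one
Product: 29 7-methoxy-8-methyl-2H-chromen-2-one
Conditions: MeI, K2CO3, acetone, reflux
Reagents that add atoms: iodomethane, CI
Why: Williamson O-methylation of the phenoxide.

Step 17
Reactants: 29 7-methoxy-8-methyl-2H-chromen-2-one
Product: 30 8-(bromomethyl)-7-methoxy-2H-chromen-2-one
Conditions: N-bromosuccinimide, AIBN (cat.), PhCF3, reflux
Reagents that add atoms: N-bromosuccinimide, O=C1CCC(=O)N1Br
Why: Wohl–Ziegler bromination: under radical-chain conditions in a non-polar solvent the benzylic hydrogen of the 8-methyl group is abstracted in preference to ionic bromination of the ring.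

Step 18
Reactants: 30 8-(bromomethyl)-7-methoxy-2H-chromen-2-one
Product: 31 diethyl [(7-methoxy-2-oxo-2H-chromen-8-yl)methyl]phosphonate
Conditions: P(OEt)3, neat, 140 °C
Reagents that add atoms: triethyl phosphite, CCOP(OCC)OCC
Why: Michaelis–Arbuzov reaction of the benzylic bromide with triethyl phosphite.

Step 19
Reactants: 31 diethyl [(7-methoxy-2-oxo-2H-chromen-8-yl)methyl]phosphonate; 26 (1S,2S)-2-(7-methoxy-2-oxo-2H-chromen-6-yl)-1,4-dimethylcyclohex-3-ene-1-carbaldehyde
Product: 33 7-methoxy-6-{(1R,6R)-6-[(E)-2-(7-methoxy-2-oxo-2H-chromen-8-yl)ethenyl]-3,6-dimethylcyclohex-2-en-1-yl}-2H-chromen-2-one, via phosphonate carbanion 32 (not isolated)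
Conditions: NaN(SiMe3)2 (1.1 equiv), THF, −78 °C; then 26, −78 → 0 °C
Reagents that add atoms: none
Why: Horner–Wadsworth–Emmons olefination: the benzylic phosphonate carbanion 32 adds to the non-enolisable aldehyde and the adduct eliminates diethyl phosphate to give the E-alkene, the preferred geometry for an aryl-stabilised phosphonate and a bulky α-quaternary aldehyde, and no stereocentre is touched.

## Compound list

1 | (R)-linalool, (3R)-3,7-dimethylocta-1,6-dien-3-ol | CC(C)=CCC[C@@](C)(O)C=C | starting material
2 | (3R)-5-(5,5-dimethyl-1,2,4-trioxolan-3-yl)-3-methylpent-1-en-3-ol (secondary ozonide) | CC1(C)OOC(CC[C@@](C)(O)C=C)O1 | intermediate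
3 | (4R)-4-hydroxy-4-methylhex-5-enal | O=CCC[C@@](C)(O)C=C | intermediate
4 | (5R)-5-ethenyl-5-methyloxolan-2-ol (anomer mixture) | OC1CC[C@](C)(C=C)O1 | intermediate
5 | (3R)-7-methoxy-3-methylhepta-1,6-dien-3-ol (E/Z mixture) | COC=CCC[C@@](C)(O)C=C | intermediate
6 | (5R)-5-hydroxy-5-methylhept-6-enal | O=CCCC[C@@](C)(O)C=C | intermediate
7 | (6R)-6-ethenyl-6-methyloxan-2-ol (anomer mixture) | OC1CCC[C@](C)(C=C)O1 | intermediate
8 | (6R)-6-ethenyl-6-methyloxan-2-one | O=C1CCC[C@](C)(C=C)O1 | intermediate
9 | lithium (2R)-2-ethenyl-2-methyl-3,4-dihydro-2H-pyran-6-olate | [Li+].[O-]C1=CCC[C@](C)(C=C)O1 | intermediate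
10 | (6R)-6-ethenyl-3,6-dimethyloxan-2-one (both C3 epimers) | CC1CC[C@](C)(C=C)OC1=O | intermediate
11 | 1-iodo-2,4-dimethoxybenzene | COc1ccc(I)c(OC)c1 | starting material
12 | (6R)-6-[(E)-2-(2,4-dimethoxyphenyl)ethenyl]-3,6-dimethyloxan-2-one (both C3 epimers) | CC1CC[C@](C)(/C=C/c2ccc(OC)cc2OC)OC1=O | intermediate
13 | lithium (2R)-2-[(E)-2-(2,4-dimethoxyphenyl)ethenyl]-2,5-dimethyl-3,4-dihydro-2H-pyran-6-olate | [Li+].CC1=C([O-])O[C@@](C)(/C=C/c2ccc(OC)cc2OC)CC1 | intermediate
14 | tert-butyl({(2R)-2-[(E)-2-(2,4-dimethoxyphenyl)ethenyl]-2,5-dimethyl-3,4-dihydro-2H-pyran-6-yl}oxy)dimethylsilane | CC1=C(O[Si](C)(C)C(C)(C)C)O[C@@](C)(/C=C/c2ccc(OC)cc2OC)CC1 | intermediate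
15 | tert-butyldimethylsilyl (1S,2S)-2-(2,4-dimethoxyphenyl)-1,4-dimethylcyclohex-3-ene-1-carboxylate | COc1ccc([C@@H]2C=C(C)CC[C@]2(C)C(=O)O[Si](C)(C)C(C)(C)C)c(OC)c1 | intermediate
16 | (1S,2S)-2-(2,4-dimethoxyphenyl)-1,4-dimethylcyclohex-3-ene-1-carboxylic acid | COc1ccc([C@@H]2C=C(C)CC[C@]2(C)C(=O)O)c(OC)c1 | intermediate
17 | [(1S,2R)-2-(2,4-dimethoxyphenyl)-1,4-dimethylcyclohex-3-en-1-yl]methanol | COc1ccc([C@@H]2C=C(C)CC[C@]2(C)CO)c(OC)c1 | intermediate
18 | [(1S,2R)-2-(2,4-dimethoxyphenyl)-1,4-dimethylcyclohex-3-en-1-yl]methyl acetate | COc1ccc([C@@H]2C=C(C)CC[C@]2(C)COC(C)=O)c(OC)c1 | intermediate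
19 | N-({5-[(1R,6S)-6-(acetoxymethyl)-3,6-dimethylcyclohex-2-en-1-yl]-2,4-dimethoxyphenyl}methylidene)-N-methylmethanaminium dichlorophosphate | COc1cc(OC)c(C=[N+](C)C)cc1[C@@H]1C=C(C)CC[C@]1(C)COC(C)=O.[O-]P(Cl)(Cl)=O | intermediate
20 | [(1S,2R)-2-(5-formyl-2,4-dimethoxyphenyl)-1,4-dimethylcyclohex-3-en-1-yl]methyl acetate | COc1cc(OC)c(C=O)cc1[C@@H]1C=C(C)CC[C@]1(C)COC(C)=O | intermediate
21 | [(1S,2R)-2-{4-[(dichloroboranyl)oxy]-5-formyl-2-methoxyphenyl}-1,4-dimethylcyclohex-3-en-1-yl]methyl acetate | COc1cc(OB(Cl)Cl)c(C=O)cc1[C@@H]1C=C(C)CC[C@]1(C)COC(C)=O | intermediate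
22 | [(1S,2R)-2-(5-formyl-4-hydroxy-2-methoxyphenyl)-1,4-dimethylcyclohex-3-en-1-yl]methyl acetate | COc1cc(O)c(C=O)cc1[C@@H]1C=C(C)CC[C@]1(C)COC(C)=O | intermediate
23 | ethyl 3-{5-[(1R,6S)-6-(acetoxymethyl)-3,6-dimethylcyclohex-2-en-1-yl]-2-hydroxy-4-methoxyphenyl}prop-2-enoate (E/Z mixture) | CCOC(=O)C=Cc1cc([C@@H]2C=C(C)CC[C@]2(C)COC(C)=O)c(OC)cc1O | intermediate
24 | [(1S,2R)-2-(7-methoxy-2-oxo-2H-chromen-6-yl)-1,4-dimethylcyclohex-3-en-1-yl]methyl acetate | COc1cc2oc(=O)ccc2cc1[C@@H]1C=C(C)CC[C@]1(C)COC(C)=O | intermediate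
25 | 6-[(1R,6S)-6-(hydroxymethyl)-3,6-dimethylcyclohex-2-en-1-yl]-7-methoxy-2H-chromen-2-one | COc1cc2oc(=O)ccc2cc1[C@@H]1C=C(C)CC[C@]1(C)CO | intermediate
26 | (1S,2S)-2-(7-methoxy-2-oxo-2H-chromen-6-yl)-1,4-dimethylcyclohex-3-ene-1-carbaldehyde | COc1cc2oc(=O)ccc2cc1[C@@H]1C=C(C)CC[C@]1(C)C=O | intermediate
27 | 2-methylresorcinol | Cc1c(O)cccc1O | starting material
28 | 7-hydroxy-8-methyl-2H-chromen-2-one | Cc1c(O)ccc2ccc(=O)oc12 | intermediate
29 | 7-methoxy-8-methyl-2H-chromen-2-one | COc1ccc2ccc(=O)oc2c1C | intermediate
30 | 8-(bromomethyl)-7-methoxy-2H-chromen-2-one | COc1ccc2ccc(=O)oc2c1CBr | intermediate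
31 | diethyl [(7-methoxy-2-oxo-2H-chromen-8-yl)methyl]phosphonate | CCOP(=O)(OCC)Cc1c(OC)ccc2ccc(=O)oc12 | intermediate
32 | sodium (diethoxyphosphoryl)(7-methoxy-2-oxo-2H-chromen-8-yl)methanide | [Na+].CCOP(=O)(OCC)[CH-]c1c(OC)ccc2ccc(=O)oc12 | intermediate
33 | 7-methoxy-6-{(1R,6R)-6-[(E)-2-(7-methoxy-2-oxo-2H-chromen-8-yl)ethenyl]-3,6-dimethylcyclohex-2-en-1-yl}-2H-chromen-2-one | COc1cc2oc(=O)ccc2cc1[C@@H]1C=C(C)CC[C@]1(C)/C=C/c1c(OC)ccc2ccc(=O)oc12 | target

## Step count and risks

Total step count: 19. Longest linear sequence: 15 steps (steps 1–14 and 19); the coumarin B branch is 4 steps (15–18).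

Steps most likely to fail:

1. Step 7. Heterolysis of the tertiary, aryl-conjugated allylic C–O bond of the ketene acetal may outrun the concerted shift. That would lead to elimination, or to a stepwise recombination with loss of the cis relationship and of chirality transfer. The congested boat, which builds a quaternary centre next to a tertiary one, may also need temperatures at which the ketene acetal decomposes. The fallback sets out from 11 and comes back to the route at 17. Heck coupling of 11 with 2-methylbut-3-en-2-ol (Pd(OAc)2, NaHCO3, Bu4NCl, DMF, 80 °C) should give (E)-4-(2,4-dimethoxyphenyl)-2-methylbut-3-en-2-ol F1. Dehydration (MsCl, Et3N, CH2Cl2) should give 1-[(E)-3-methylbuta-1,3-dienyl]-2,4-dimethoxybenzene F2, to be used at once because such dienes dimerise. An enantioselective Diels–Alder reaction of F2 with methacrolein, catalysed by a triflimide-activated B-(o-tolyl) oxazaborolidine made from diphenylprolinol, should give (1S,2S)-2-(2,4-dimethoxyphenyl)-1,4-dimethylcyclohex-3-ene-1-carbaldehyde F3. The catalyst enantiomer is the one that gives the (1S,2S) adduct; which one that is has to be fixed by correlation with 17 from the main route. The 1-aryl and 3-methyl groups of the diene both direct the formyl-bearing carbon next to the aryl-bearing carbon, and the endo mode should put aryl cis to formyl. Reduction with NaBH4 in MeOH then gives 17.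

2. Step 6. β-Acyloxy elimination from the alkylpalladium intermediate, or ionisation of the allylic lactone by zerovalent palladium, would open the ring. Silver-promoted ionisation of the electron-rich product may also erode the yield. The fallback sets out from 10 and comes back at 12. Cross-metathesis of 10 with an excess of 1-ethenyl-2,4-dimethoxybenzene F4 (made by Wittig methylenation of 2,4-dimethoxybenzaldehyde), using RuCl2(H2IMes)(=CH-C6H4-2-OiPr), the second-generation Hoveyda–Grubbs catalyst, in toluene at 60 °C, should give the E-styryl lactone 12. The vinyl group on a fully substituted allylic carbon does not homodimerise, so it should pair selectively with the styrene.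

3. Step 19. Slow addition to the hindered α-quaternary aldehyde may let the phosphonate carbanion add in conjugate fashion to a coumarin C3=C4 bond or attack a lactone carbonyl, so that conversion to the alkene stays low. The fallback sets out from 26 and comes back at 33. Wittig methylenation of 26 ([Ph3PCH3]Br, KOtBu, THF, −78 → 0 °C) should give 6-[(1R,6R)-6-ethenyl-3,6-dimethylcyclohex-2-en-1-yl]-7-methoxy-2H-chromen-2-one F5. Separately, iodination of 7-hydroxycoumarin (I2, KI, aqueous NH3) should give 7-hydroxy-8-iodo-2H-chromen-2-one F6, and O-methylation (MeI, K2CO3, acetone) should give 8-iodo-7-methoxy-2H-chromen-2-one F7. Heck coupling of F5 with F7 (Pd(OAc)2, NaHCO3, Bu4NCl, DMF, 90 °C) should then arylate the terminal vinyl carbon and give the E-alkene 33.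

Further compounds

F1 | step 7 | (E)-4-(2,4-dimethoxyphenyl)-2-methylbut-3-en-2-ol | COc1ccc(/C=C/C(C)(C)O)c(OC)c1
F2 | step 7 | 1-[(E)-3-methylbuta-1,3-dienyl]-2,4-dimethoxybenzene | COc1ccc(/C=C/C(C)=C)c(OC)c1
F3 | step 7 | (1S,2S)-2-(2,4-dimethoxyphenyl)-1,4-dimethylcyclohex-3-ene-1-carbaldehyde | COc1ccc([C@@H]2C=C(C)CC[C@]2(C)C=O)c(OC)c1
F4 | step 6 | 1-ethenyl-2,4-dimethoxybenzene | C=Cc1ccc(OC)cc1OC
F5 | step 19 | 6-[(1R,6R)-6-ethenyl-3,6-dimethylcyclohex-2-en-1-yl]-7-methoxy-2H-chromen-2-one | COc1cc2oc(=O)ccc2cc1[C@@H]1C=C(C)CC[C@]1(C)C=C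
F6 | step 19 | 7-hydroxy-8-iodo-2H-chromen-2-one | Oc1ccc2ccc(=O)oc2c1I
F7 | step 19 | 8-iodo-7-methoxy-2H-chromen-2-one | COc1ccc2ccc(=O)oc2c1I
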